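## Retrosynthetic overview

1. 21 ⇐ 20: ring-closing metathesis at C4=C5 closes the ten-membered carbocycle last; the five-membered lactone is formed before it.
2. 20 ⇐ 19 ⇐ 16: the cis α-methylene-γ-lactone comes from Pd-catalysed cyclocarbonylation of the C6 hydroxyl/C7 ethynyl pair, after the C8 hydroxyl has been capped as the tiglate.
3. 16 ⇐ 13 + 6: the C7–C8 bond and both stereocentres come from anti-selective allenylindium (Marshall) addition of propargylic mesylate 13 (fragment B) to aldehyde 6 (fragment A).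
4. 6 ⇐ 5 ⇐ 1: the C9–C10 bond and the C10 carbinol come from a proposed new copper–bis(oxazoline) aldol of an acetaldehyde enol silane with vicinal diketone 5.
5. 13 ⇐ 7 + 8: the C6 stereocentre comes from Brown γ-alkoxyallylboration of ynal 8, followed by Mitsunobu inversion of the propargylic carbinol.

Assumption: the SMILES is read as the 4Z, 6R, 7S, 8R, 10R germacranolide with a cis-fused 12,6-lactone and an (E)-2-methylbut-2-enoate (tiglate) at C8; germacrane numbering (C1 ketone, C4=C5, C6 lactone carbinol, C8 ester carbinol, C10 tertiary carbinol, C11–C13 methylene lactone) is used in the explanations.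

## Route

Step 1
Reactants: 1 4-methylpent-4-enoic acid
Product: 3 N-methoxy-N,4-dimethylpent-4-enamide, via acyl imidazole 2 (not isolated)
Conditions: CDI, CH2Cl2, 0 °C to rt; then MeNHOMe·HCl, rt
Reagents that add atoms: N,O-dimethylhydroxylamine hydrochloride (CNOC.Cl)
Why: CDI activates the acid as the acyl imidazole, which the hydroxylamine aminolyses to the Weinreb amide (amide coupling); the remote 1,1-disubstituted alkene is inert.

Step 2
Reactants: 3 N-methoxy-N,4-dimethylpent-4-enamide
Product: 5 6-methylhept-6-ene-2,3-dione, via ethoxy enone 4 (not isolated)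
Conditions: ethyl vinyl ether, t-BuLi, THF, −78 to 0 °C; then 3, −78 °C; then 1 M HCl, rt
Reagents that add atoms: ethyl vinyl ether (C=COCC); water (O)
Why: 1-ethoxyvinyllithium (an acetyl anion equivalent) adds once to the Weinreb amide through the chelated tetrahedral intermediate (Weinreb ketone synthesis), and acid hydrolysis of the enol ether in 4 unmasks the second carbonyl.

Step 3
Reactants: 5 6-methylhept-6-ene-2,3-dione
Product: 6 (3R)-3,7-dimethyl-4-oxo-3-[(trimethylsilyl)oxy]oct-7-enal
Conditions: Cu(OTf)2 (10 mol%), (R,R)-t-Bu-box (11 mol%), trimethyl(vinyloxy)silane (2 equiv), THF, −78 to −40 °C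
Reagents that add atoms: trimethyl(vinyloxy)silane (C=CO[Si](C)(C)C)
Why: Proposed new method: the C2-symmetric divalent-copper bis(oxazoline) Lewis acid binds diketone 5 as a five-membered O,O-chelate, the acetaldehyde enol silane attacks the less hindered acetyl carbonyl (C10) on the re face left open by the (R,R)-tert-butyl groups (the enantiomeric ligand is known to direct si-face attack on chelated pyruvates), which sets 10R, and silyl transfer to the copper aldolate releases the β-silyloxy aldehyde 6, which cannot chelate and so does not react further; the closest known reaction type is the copper–bis(oxazoline)-catalysed Mukaiyama aldol addition of silyl ketene thioacetals and ketone enol silanes to pyruvates and vicinal diketones, where an aldehyde-derived enol silane has not been shown as donor.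

Step 4
Reactants: 7 3-(methoxymethoxy)prop-1-ene; 8 3-(trimethylsilyl)prop-2-ynal
Product: 10 (3R,4R)-4-(methoxymethoxy)-1-(trimethylsilyl)hex-5-en-1-yn-3-ol, via allylborane 9 (not isolated)
Conditions: 7, s-BuLi, THF, −78 °C; (−)-Ipc2BOMe; BF3·OEt2; then 8, −78 °C; HOCH2CH2NH2, rt
Reagents that add atoms: none
Why: Brown asymmetric γ-alkoxyallylboration: the (Z)-γ-alkoxyallylborane 9 adds through a chair Zimmerman–Traxler transition state to the si face of 8 (control by the isopinocampheyl groups derived from (+)-α-pinene), giving the syn (3R,4R) mono-protected diol and with it the future C6 stereocentre.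

Step 5
Reactants: 10 (3R,4R)-4-(methoxymethoxy)-1-(trimethylsilyl)hex-5-en-1-yn-3-ol
Product: 11 (3S,4R)-4-(methoxymethoxy)-1-(trimethylsilyl)hex-5-en-1-yn-3-yl 4-nitrobenzoate
Conditions: 4-nitrobenzoic acid, PPh3, DIAD, THF, 0 °C to rt
Reagents that add atoms: 4-nitrobenzoic acid (O=C(O)c1ccc(cc1)[N+](=O)[O-])
Why: Mitsunobu esterification inverts the propargylic carbinol carbon by SN2 displacement of the oxyphosphonium, turning the syn (3R,4R) pattern into the anti (3S,4R) pattern needed for the coupling.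

Step 6
Reactants: 11 (3S,4R)-4-(methoxymethoxy)-1-(trimethylsilyl)hex-5-en-1-yn-3-yl 4-nitrobenzoate
Product: 12 (3S,4R)-4-(methoxymethoxy)hex-5-en-1-yn-3-ol
Conditions: K2CO3, MeOH, 0 °C to rt
Reagents that add atoms: none
Why: Carbonate-mediated methanolysis cleaves the nitrobenzoate (transesterification) and the alkynyl C–Si bond in one operation without touching either stereocentre.

Step 7
Reactants: 12 (3S,4R)-4-(methoxymethoxy)hex-5-en-1-yn-3-ol
Product: 13 (3S,4R)-4-(methoxymethoxy)hex-5-en-1-yn-3-yl methanesulfonate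
Conditions: MsCl, Et3N, CH2Cl2, −20 °C
Reagents that add atoms: methanesulfonyl chloride (CS(=O)(=O)Cl)
Why: Sulfonylation of the secondary propargylic alcohol at oxygen (retention) gives the leaving group for palladium-mediated allenylmetal formation.

Step 8
Reactants: 13 (3S,4R)-4-(methoxymethoxy)hex-5-en-1-yn-3-yl methanesulfonate; 6 (3R)-3,7-dimethyl-4-oxo-3-[(trimethylsilyl)oxy]oct-7-enal
Product: 16 (3R,4S,5R,7R)-4-ethynyl-5,7-dihydroxy-3-(methoxymethoxy)-7,11-dimethyldodeca-1,11-dien-8-one, via allenylindium 14 (not isolated), via silyl ether 15 (not isolated)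
Conditions: Pd(dppf)Cl2 (5 mol%), InI (1.5 equiv), THF–HMPA (3:1), rt; then 1 M HCl, THF, 0 °C
Reagents that add atoms: none
Why: Marshall propargylation: zerovalent palladium displaces the mesylate anti-SN2′, transmetalation with InI gives allenylindium 14, and 14 adds to the aldehyde (not the hindered ketone) through a cyclic syn-SE2′ transition state, so C7 is formed with net inversion of the mesylate carbon (7S) and C8 anti to it (8R); dilute acid then removes the tertiary trimethylsilyl ether.

Step 9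
Reactants: 16 (3R,4S,5R,7R)-4-ethynyl-5,7-dihydroxy-3-(methoxymethoxy)-7,11-dimethyldodeca-1,11-dien-8-one
Product: 17 (3R,4S,5R,7R)-4-ethynyl-7-hydroxy-3-(methoxymethoxy)-7,11-dimethyl-8-oxododeca-1,11-dien-5-yl (2E)-2-methylbut-2-enoate
Conditions: tigloyl chloride, pyridine, DMAP (cat.), CH2Cl2, 0 °C to rt
Reagents that add atoms: (E)-2-methylbut-2-enoyl chloride (C/C=C(\C)C(=O)Cl)
Why: DMAP-catalysed acylation (esterification) takes place at the secondary C8 hydroxyl because the tertiary α-ketol hydroxyl is too hindered; the E geometry of the acyl group is retained.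

Step 10
Reactants: 17 (3R,4S,5R,7R)-4-ethynyl-7-hydroxy-3-(methoxymethoxy)-7,11-dimethyl-8-oxododeca-1,11-dien-5-yl (2E)-2-methylbut-2-enoate
Product: 19 (3R,4R,5R,7R)-4-ethynyl-3,7-dihydroxy-7,11-dimethyl-8-oxododeca-1,11-dien-5-yl (2E)-2-methylbut-2-enoate, via bromomethyl ether 18 (not isolated)
Conditions: Me2BBr (3 equiv), CH2Cl2, −78 °C; then THF, aq. NaHCO3, 0 °C
Reagents that add atoms: none
Why: Guindon acetal cleavage: Me2BBr converts the methoxymethyl ether into bromomethyl ether 18 at −78 °C, which is hydrolysed on bicarbonate work-up, while ester, ketone, alkyne and alkenes are left intact (the change of the C4 descriptor from S to R is only a priority change).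

Step 11
Reactants: 19 (3R,4R,5R,7R)-4-ethynyl-3,7-dihydroxy-7,11-dimethyl-8-oxododeca-1,11-dien-5-yl (2E)-2-methylbut-2-enoate
Product: 20 (1R,3R)-1-[(2R,3S)-2-ethenyl-4-methylidene-5-oxooxolan-3-yl]-3-hydroxy-3,7-dimethyl-4-oxooct-7-en-1-yl (2E)-2-methylbut-2-enoate
Conditions: PdCl2 (10 mol%), thiourea (10 mol%), CO (3 atm), acetone, 50 °C
Reagents that add atoms: carbon monoxide ([C-]#[O+])
Why: Norton-type palladium-catalysed cyclocarbonylation: the alkoxycarbonyl–palladium species formed at the C6 hydroxyl adds syn across the neighbouring terminal alkyne (5-exo) and protonolysis gives the α-methylene-γ-lactone; the cis fusion follows from the fixed C6 and C7 configurations, and only the C6 hydroxyl is free to cyclise.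

Step 12
Reactants: 20 (1R,3R)-1-[(2R,3S)-2-ethenyl-4-methylidene-5-oxooxolan-3-yl]-3-hydroxy-3,7-dimethyl-4-oxooct-7-en-1-yl (2E)-2-methylbut-2-enoate
Product: 21 (3aS,4R,6R,10Z,11aR)-6-hydroxy-6,10-dimethyl-3-methylidene-2,7-dioxo-2,3,3a,4,5,6,7,8,9,11a-decahydrocyclodeca[b]furan-4-yl (2E)-2-methylbut-2-enoate
Conditions: second-generation Grubbs catalyst (H2IMes)(PCy3)Cl2Ru=CHPh (15 mol%), toluene (1 mM), 80 °C
Reagents that add atoms: none
Why: Ring-closing metathesis between the C6 vinyl group and the 1,1-disubstituted alkene, held cis on the lactone, forms the trisubstituted C4=C5 alkene of the ten-membered ring with loss of ethylene; the Z geometry is the one expected for a ten-membered ring closed across a cis-fused lactone, and the conjugated trisubstituted tiglate and the methylene lactone alkenes stay spectators.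

## Compound list

1 | 4-methylpent-4-enoic acid | C=C(C)CCC(=O)O | starting material
2 | 1-(imidazol-1-yl)-4-methylpent-4-en-1-one (acyl imidazole) | C=C(C)CCC(=O)n1ccnc1 | intermediate
3 | N-methoxy-N,4-dimethylpent-4-enamide | C=C(C)CCC(=O)N(C)OC | intermediate
4 | 2-ethoxy-6-methylhepta-1,6-dien-3-one | C=C(C)CCC(=O)C(=C)OCC | intermediate
5 | 6-methylhept-6-ene-2,3-dione | C=C(C)CCC(=O)C(C)=O | intermediate
6 | (3R)-3,7-dimethyl-4-oxo-3-[(trimethylsilyl)oxy]oct-7-enal (fragment A) | C=C(C)CCC(=O)[C@](C)(O[Si](C)(C)C)CC=O | intermediate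
7 | 3-(methoxymethoxy)prop-1-ene (allyl methoxymethyl ether) | C=CCOCOC | starting material
8 | 3-(trimethylsilyl)prop-2-ynal | C[Si](C)(C)C#CC=O | starting material
9 | [(2Z)-3-(methoxymethoxy)prop-2-en-1-yl]bis[(1R,2S,3R,5R)-2,6,6-trimethylbicyclo[3.1.1]heptan-3-yl]borane | COCO/C=C\CB([C@@H]1C[C@@H]2C[C@H]([C@H]1C)C2(C)C)[C@@H]1C[C@@H]2C[C@H]([C@H]1C)C2(C)C | intermediate
10 | (3R,4R)-4-(methoxymethoxy)-1-(trimethylsilyl)hex-5-en-1-yn-3-ol | C[Si](C)(C)C#C[C@@H](O)[C@H](OCOC)C=C | intermediate
11 | (3S,4R)-4-(methoxymethoxy)-1-(trimethylsilyl)hex-5-en-1-yn-3-yl 4-nitrobenzoate | C[Si](C)(C)C#C[C@H](OC(=O)c1ccc(cc1)[N+](=O)[O-])[C@H](OCOC)C=C | intermediate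
12 | (3S,4R)-4-(methoxymethoxy)hex-5-en-1-yn-3-ol | C#C[C@H](O)[C@H](OCOC)C=C | intermediate
13 | (3S,4R)-4-(methoxymethoxy)hex-5-en-1-yn-3-yl methanesulfonate (fragment B) | C#C[C@H](OS(C)(=O)=O)[C@H](OCOC)C=C | intermediate
14 | iodo[(aS,4R)-4-(methoxymethoxy)hexa-1,2,5-trien-1-yl]indium methanesulfonate (indium anti to the departed mesylate; the allene axis is not encoded in the SMILES) | CS(=O)(=O)O[In](I)C=C=C[C@H](OCOC)C=C | intermediate
15 | (3R,4S,5R,7R)-4-ethynyl-5-hydroxy-3-(methoxymethoxy)-7,11-dimethyl-7-[(trimethylsilyl)oxy]dodeca-1,11-dien-8-one | C#C[C@H]([C@H](OCOC)C=C)[C@H](O)C[C@@](C)(O[Si](C)(C)C)C(=O)CCC(C)=C | intermediate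
16 | (3R,4S,5R,7R)-4-ethynyl-5,7-dihydroxy-3-(methoxymethoxy)-7,11-dimethyldodeca-1,11-dien-8-one | C#C[C@H]([C@H](OCOC)C=C)[C@H](O)C[C@@](C)(O)C(=O)CCC(C)=C | intermediate
17 | (3R,4S,5R,7R)-4-ethynyl-7-hydroxy-3-(methoxymethoxy)-7,11-dimethyl-8-oxododeca-1,11-dien-5-yl (2E)-2-methylbut-2-enoate | C#C[C@H]([C@H](OCOC)C=C)[C@H](OC(=O)/C(C)=C/C)C[C@@](C)(O)C(=O)CCC(C)=C | intermediate
18 | (3R,4S,5R,7R)-3-(bromomethoxy)-4-ethynyl-7-hydroxy-7,11-dimethyl-8-oxododeca-1,11-dien-5-yl (2E)-2-methylbut-2-enoate | C#C[C@H]([C@H](OCBr)C=C)[C@H](OC(=O)/C(C)=C/C)C[C@@](C)(O)C(=O)CCC(C)=C | intermediate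
19 | (3R,4R,5R,7R)-4-ethynyl-3,7-dihydroxy-7,11-dimethyl-8-oxododeca-1,11-dien-5-yl (2E)-2-methylbut-2-enoate | C#C[C@H]([C@H](O)C=C)[C@H](OC(=O)/C(C)=C/C)C[C@@](C)(O)C(=O)CCC(C)=C | intermediate
20 | (1R,3R)-1-[(2R,3S)-2-ethenyl-4-methylidene-5-oxooxolan-3-yl]-3-hydroxy-3,7-dimethyl-4-oxooct-7-en-1-yl (2E)-2-methylbut-2-enoate | C=C1C(=O)O[C@H](C=C)[C@@H]1[C@H](OC(=O)/C(C)=C/C)C[C@@](C)(O)C(=O)CCC(C)=C | intermediate
21 | (3aS,4R,6R,10Z,11aR)-6-hydroxy-6,10-dimethyl-3-methylidene-2,7-dioxo-2,3,3a,4,5,6,7,8,9,11a-decahydrocyclodeca[b]furan-4-yl (2E)-2-methylbut-2-enoate (CNP0345906.4) | C=C1C(=O)O[C@@H]2/C=C(/C)CCC(=O)[C@](C)(O)C[C@@H](OC(=O)/C(C)=C/C)[C@H]12 | target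

## Step count and risks

Total step count: 12. Longest linear sequence: 9 steps (steps 4 to 12, from 7 and 8 to 21).

The three steps most likely to fail:

**Step 3 (proposed new aldol).** The acetaldehyde enol silane is a much weaker nucleophile than the silyl ketene acetals normally used, so conversion, the acetyl/alkyl-carbonyl regioselectivity and the enantioselectivity are all untested. The fallback uses known chemistry, sets out from 5 and comes back to the route at 6. Diketone 5 is treated with 1-(ethylsulfanyl)-1-[(trimethylsilyl)oxy]ethene under the same Cu(OTf)2/(R,R)-t-Bu-box catalysis in THF at −78 °C, the established thioester-enolate version of this chelation-controlled aldol, to give the thioester S-ethyl (3R)-3,7-dimethyl-4-oxo-3-[(trimethylsilyl)oxy]oct-7-enethioate F1. Fukuyama reduction of F1 (Et3SiH, Pd/C, acetone, rt) then gives aldehyde 6.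

**Step 8 (allenylindium coupling).** Aldehyde 6 is α-unbranched, so the anti/syn ratio may be modest, and the allenylindium carries a neighbouring methoxymethoxy group that could be lost by 1,4-elimination. The fallback sets out from 13 (with 6) and comes back at 16. Mesylate 13 is converted with HSiCl3, CuCl (cat.) and i-Pr2NEt in Et2O–MeCN, by anti-SN2′ substitution, into the allenylsilane trichloro[(aS,4R)-4-(methoxymethoxy)hexa-1,2,5-trien-1-yl]silane F2. DMF-promoted addition of F2 to 6 at 0 °C runs through a closed transition state at hypervalent silicon with the same net stereochemical course, and work-up with 1 M HCl gives 15 and then 16.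

**Step 12 (ring-closing metathesis).** A ten-membered ring with a trisubstituted alkene has to close across a rigid cis-fused lactone; dimerisation, a poor Z/E ratio or failure to cyclise are possible. The fallback forms the carbocycle first and the lactone last; it sets out from 17 and comes back at 21.
- Branched methoxycarbonylation of the terminal alkyne of 17 (Pd(OAc)2, 2-pyridyldiphenylphosphine, MsOH cat., CO, MeOH, 45 °C) gives the open-chain acrylate methyl (3S,4R)-3-[(1R,3R)-3-hydroxy-3,7-dimethyl-1-{[(2E)-2-methylbut-2-enoyl]oxy}-4-oxooct-7-en-1-yl]-4-(methoxymethoxy)-2-methylidenehex-5-enoate F3.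
- Ring-closing metathesis of this conformationally free diene (same ruthenium catalyst, toluene, 80 °C) gives the cyclodecene methyl 2-[(1S,2R,3Z,8R,10R)-8-hydroxy-2-(methoxymethoxy)-4,8-dimethyl-10-{[(2E)-2-methylbut-2-enoyl]oxy}-7-oxocyclodec-3-en-1-yl]prop-2-enoate F4.
- Me2BBr (CH2Cl2, −78 °C, bicarbonate work-up) removes the methoxymethyl ether to give the hydroxy ester methyl 2-[(1R,2R,3Z,8R,10R)-2,8-dihydroxy-4,8-dimethyl-10-{[(2E)-2-methylbut-2-enoyl]oxy}-7-oxocyclodec-3-en-1-yl]prop-2-enoate F5.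
- Acid-catalysed lactonisation of F5 (PPTS, benzene, 50 °C) closes the cis-fused lactone of 21.

## Further compounds

F1 | step 3 | S-ethyl (3R)-3,7-dimethyl-4-oxo-3-[(trimethylsilyl)oxy]oct-7-enethioate | C=C(C)CCC(=O)[C@](C)(O[Si](C)(C)C)CC(=O)SCC
F2 | step 8 | trichloro[(aS,4R)-4-(methoxymethoxy)hexa-1,2,5-trien-1-yl]silane | Cl[Si](Cl)(Cl)C=C=C[C@H](OCOC)C=C
F3 | step 12 | methyl (3S,4R)-3-[(1R,3R)-3-hydroxy-3,7-dimethyl-1-{[(2E)-2-methylbut-2-enoyl]oxy}-4-oxooct-7-en-1-yl]-4-(methoxymethoxy)-2-methylidenehex-5-enoate | C=C(C(=O)OC)[C@H]([C@H](OCOC)C=C)[C@H](OC(=O)/C(C)=C/C)C[C@@](C)(O)C(=O)CCC(C)=C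
F4 | step 12 | methyl 2-[(1S,2R,3Z,8R,10R)-8-hydroxy-2-(methoxymethoxy)-4,8-dimethyl-10-{[(2E)-2-methylbut-2-enoyl]oxy}-7-oxocyclodec-3-en-1-yl]prop-2-enoate | C=C(C(=O)OC)[C@@H]1[C@H](OCOC)/C=C(/C)CCC(=O)[C@](C)(O)C[C@H]1OC(=O)/C(C)=C/C
F5 | step 12 | methyl 2-[(1R,2R,3Z,8R,10R)-2,8-dihydroxy-4,8-dimethyl-10-{[(2E)-2-methylbut-2-enoyl]oxy}-7-oxocyclodec-3-en-1-yl]prop-2-enoate | C=C(C(=O)OC)[C@@H]1[C@H](O)/C=C(/C)CCC(=O)[C@](C)(O)C[C@H]1OC(=O)/C(C)=C/C
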